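## Retrosynthetic overview

- **Feature:** in the pyrrole ring, C3 is bonded to the benzene ring (at C3a) and C2 to N1. The C2=C3 bond can therefore be cut into two carbonyl carbons sitting ortho to each other on a 3,6-dibromoaniline core: an aryl aldehyde (C3) and an anilide C=O (C2).
- **Late bromines:** C3–Br comes from electrophilic substitution and C2–Br from ipso-bromodecarboxylation of a C2 acid. The anilide partner is therefore an ethyl oxamate.
- **Ring order:** the benzene ring is bought with the C4 and C7 bromines in place. The pyrrole ring is the only ring formed, by low-valent-titanium reductive oxo-amide coupling.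
- **Oxo-amide:** 1,4-dibromo-2-fluorobenzene is lithiated and formylated between F and Br, fluoride is exchanged for azide and then amine, and the nitrogen is acylated with ethyl chlorooxoacetate.

Key step: step 5

Remark: the target has no stereocentre, LiN(i-Pr)2 is taken as the commercial solution, and the aryl azide intermediate is handled in solution and never heated neat.

## Route

Step 1
Reactants: 1 1,4-dibromo-2-fluorobenzene; 2 N,N-dimethylformamide
Product: 5 3,6-dibromo-2-fluorobenzaldehyde, via 3,6-dibromo-2-fluorophenyllithium 3 (not isolated), via lithium hemiaminal alkoxide 4 (not isolated)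
Conditions: LiN(i-Pr)2 (1.1 equiv), THF, −78 °C, 45 min; 2 (1.5 equiv), −78 °C; 1 M HCl quench, −78 °C → rt
Reagents that add atoms: N,N-dimethylformamide 2, CN(C)C=O; lithium diisopropylamide, [Li+].CC(C)[N-]C(C)C (its lithium stays only in 3 and 4)
Why: Directed ortho-metalation followed by formylation with a formamide: the C3–H of 1 sits between F and Br and is the most acidic ring proton, the amide base removes it at −78 °C without Br–Li exchange, the cold aryllithium 3 is trapped by 2 before halogen dance or aryne formation can set in, and the stable adduct 4 releases the aldehyde only on acidic quench.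

Step 2
Reactants: 5 3,6-dibromo-2-fluorobenzaldehyde
Product: 6 2-azido-3,6-dibromobenzaldehyde
Conditions: NaN3 (1.3 equiv), DMSO, 40–50 °C, dark
Reagents that add atoms: sodium azide, [Na+].[N-]=[N+]=[N-]
Why: Nucleophilic aromatic substitution by addition–elimination: the formyl group ortho to C–F stabilises the Meisenheimer adduct, fluoride leaves far faster than the equally ortho-placed bromide in this mechanism, and the mild temperature keeps the ortho-azido aldehyde from losing N2.

Step 3
Reactants: 6 2-azido-3,6-dibromobenzaldehyde
Product: 8 2-amino-3,6-dibromobenzaldehyde, via iminophosphorane 7 (not isolated)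
Conditions: PPh3 (1.1 equiv), THF, 0 °C → rt; then AcOH/H2O, 50 °C
Reagents that add atoms: triphenylphosphine, c1ccc(cc1)P(c1ccccc1)c1ccccc1 (its atoms stay only in 7)
Why: Staudinger reduction: PPh3 converts the azide with loss of N2 into iminophosphorane 7 without touching the aldehyde or the C–Br bonds, warm aqueous acetic acid cleaves the P=N bond, and the flanking bromine atoms slow both aza-Wittig condensation and self-condensation of the amino aldehyde.

Step 4
Reactants: 8 2-amino-3,6-dibromobenzaldehyde; 9 ethyl chlorooxoacetate
Product: 10 ethyl 2-[(3,6-dibromo-2-formylphenyl)amino]-2-oxoacetate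
Conditions: 9 (1.3 equiv), pyridine (2 equiv), DMAP (cat.), CH2Cl2, 0 °C → rt
Reagents that add atoms: ethyl chlorooxoacetate 9, CCOC(=O)C(Cl)=O
Why: N-Acylation of an aniline with an acid chloride: the chlorocarbonyl end of 9 is far more electrophilic than its ester end and reactive enough for the hindered, weakly basic amine of 8, while pyridine binds the HCl and DMAP relays the acyl group.

Step 5
Reactants: 10 ethyl 2-[(3,6-dibromo-2-formylphenyl)amino]-2-oxoacetate
Product: 12 ethyl 4,7-dibromo-1H-indole-2-carboxylate, via cis-fused titanium diolate 11 (not isolated)
Conditions: TiCl3 (4 equiv), Zn dust (8 equiv), DME, reflux, 2 h, Ar; then 10 in DME by syringe pump over 6–8 h, reflux; filtration through silica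
Reagents that add atoms: titanium trichloride, Cl[Ti](Cl)Cl (titanium and chlorine stay only in 11)
Why: Fürstner indole synthesis, that is an intramolecular McMurry-type reductive coupling of an oxo-amide, whose closest known cases are N-(2-acylphenyl)oxamates that give indole-2-carboxylates with the ester untouched. Low-valent titanium transfers an electron to the aldehyde, the most easily reduced carbonyl of 10, and the titanium-bound ketyl carbon (later C3) adds to the neighbouring anilide carbonyl carbon (later C2), which the same oxophilic metal binds and activates. The pyrrole ring closes in a 5-exo-trig mode (C3, C3a, C7a, N1, C2) to diolate 11, and a second two-electron reduction strips both oxygens as titanium oxide species, driven by the strong Ti–O bonds and by the aromaticity of the indole. The two stereocentres of 11 are cis by the titanium bridge but are erased at once, so the product has none to control. Ring closure must beat pinacol dimerisation of the aldehyde, which slow addition into a dilute slurry, the ortho placement of the partners and the bromine flanking the formyl group should secure; the ester stays out because it would need a six-membered closure onto a less reactive carbonyl. The C4 and C7 bromines should survive, since TiCl3/Zn and TiCl4/Zn couple bromoaryl ketones to alkenes with the C–Br bonds intact.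

Step 6
Reactants: 12 ethyl 4,7-dibromo-1H-indole-2-carboxylate
Product: 14 4,7-dibromo-1H-indole-2-carboxylic acid, via lithium 4,7-dibromoindole-2-carboxylate 13 (not isolated)
Conditions: LiOH·H2O (3 equiv), THF/H2O, rt → 40 °C; then 1 M HCl to pH 2
Reagents that add atoms: lithium hydroxide, [Li+].[OH-]
Why: Ester saponification by acyl–oxygen cleavage: hydroxide attacks the unhindered C2 ester, the aryl bromides and the indole N–H are inert to LiOH at this temperature, and acidification of salt 13 should precipitate the acid.

Step 7
Reactants: 14 4,7-dibromo-1H-indole-2-carboxylic acid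
Product: 16 2,3,4,7-tetrabromo-1H-indole, via 3,4,7-tribromo-1H-indole-2-carboxylic acid 15 (not isolated)
Conditions: NBS (2.1 equiv, two portions), LiOAc (0.2 equiv), dry DMF, 0 °C → rt, dark
Reagents that add atoms: N-bromosuccinimide, O=C1CCC(=O)N1Br
Why: Electrophilic bromination at C3, the most nucleophilic free position of the indole, followed by ipso-bromodecarboxylation (ionic Hunsdiecker-type halodecarboxylation known for electron-rich pyrrole and indole carboxylic acids): the carboxylate of 15 takes up the second Br+ at C2 and regains aromaticity by losing CO2, while C5 and C6 on the doubly brominated benzene ring are too deactivated to compete.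

## Compound list

1 | 1,4-dibromo-2-fluorobenzene | Fc1cc(Br)ccc1Br | starting material
2 | N,N-dimethylformamide | CN(C)C=O | starting material
3 | 3,6-dibromo-2-fluorophenyllithium (not isolated) | [Li]c1c(F)c(Br)ccc1Br | intermediate
4 | lithium (3,6-dibromo-2-fluorophenyl)(dimethylamino)methanolate (racemic, not isolated) | [Li+].[O-]C(N(C)C)c1c(F)c(Br)ccc1Br | intermediate
5 | 3,6-dibromo-2-fluorobenzaldehyde | O=Cc1c(F)c(Br)ccc1Br | intermediate
6 | 2-azido-3,6-dibromobenzaldehyde | O=Cc1c(N=[N+]=[N-])c(Br)ccc1Br | intermediate
7 | 3,6-dibromo-2-[(triphenyl-λ5-phosphanylidene)amino]benzaldehyde (not isolated) | O=Cc1c(N=P(c2ccccc2)(c2ccccc2)c2ccccc2)c(Br)ccc1Br | intermediate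
8 | 2-amino-3,6-dibromobenzaldehyde | Nc1c(Br)ccc(Br)c1C=O | intermediate
9 | ethyl chlorooxoacetate | CCOC(=O)C(Cl)=O | starting material
10 | ethyl 2-[(3,6-dibromo-2-formylphenyl)amino]-2-oxoacetate | CCOC(=O)C(=O)Nc1c(Br)ccc(Br)c1C=O | intermediate
11 | dichlorotitanium 2,3-diolate of ethyl cis-4,7-dibromo-2,3-dihydroxyindoline-2-carboxylate (simplest formula, racemic, one enantiomer drawn, not isolated) | CCOC(=O)[C@]12Nc3c(Br)ccc(Br)c3[C@H]1O[Ti](Cl)(Cl)O2 | intermediate
12 | ethyl 4,7-dibromo-1H-indole-2-carboxylate | CCOC(=O)c1cc2c(Br)ccc(Br)c2[nH]1 | intermediate
13 | lithium 4,7-dibromo-1H-indole-2-carboxylate (not isolated) | [Li+].[O-]C(=O)c1cc2c(Br)ccc(Br)c2[nH]1 | intermediate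
14 | 4,7-dibromo-1H-indole-2-carboxylic acid | OC(=O)c1cc2c(Br)ccc(Br)c2[nH]1 | intermediate
15 | 3,4,7-tribromo-1H-indole-2-carboxylic acid (not isolated) | OC(=O)c1[nH]c2c(Br)ccc(Br)c2c1Br | intermediate
16 | 2,3,4,7-tetrabromo-1H-indole | Brc1[nH]c2c(Br)ccc(Br)c2c1Br | target

## Step count and risks

Total step count: 7. Longest linear sequence: 7 steps (1 → 16).

**Step 5.**
- Risk: the aldehyde may dimerise by intermolecular pinacol coupling. The formyl group may simply be reduced. Bromine next to the ketyl centre may be lost reductively.
- Fallback: this closes the pyrrole ring at N1–C2 by a nitrene route instead of at C2=C3. It sets out from azide 6. Wittig olefination with Ph3P=CHCO2Et (CH2Cl2, rt) should give ethyl (E)-3-(2-azido-3,6-dibromophenyl)prop-2-enoate F1. Thermolysis of F1 in xylene at about 140 °C is a Sundberg-type cyclisation of an ortho-azidostyrene: N2 is lost, nitrogen bonds to the ester-bearing alkene carbon, and a hydrogen shifts to nitrogen. This should deliver 12, where the route is rejoined.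

**Step 7.**
- Risk: ipso attack at C2 of the already deactivated tribromo acid may be sluggish. Traces of water may oxidise the pyrrole ring. Surplus NBS may brominate the benzene ring.
- Fallback: this separates loss of CO2 from bromination. It sets out from acid 14. Silver-catalysed protodecarboxylation (Ag2CO3 cat., AcOH cat., DMSO, 120 °C) should give 4,7-dibromo-1H-indole F2. Stepwise C–H bromination with NBS on silica gel in CH2Cl2 should then go first at C3 to 3,4,7-tribromo-1H-indole F3 and next at C2, arriving at target 16.

**Step 3.**
- Risk: hydrolysis of the electron-poor N-aryl iminophosphorane may be slow. It may undergo aza-Wittig condensation with the aldehyde of a second molecule. The amino aldehyde may self-condense under acid.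
- Fallback: this is a redox detour that removes the aldehyde during azide reduction. It sets out from 6. NaBH4 (MeOH, 0 °C) should give (2-azido-3,6-dibromophenyl)methanol F4. Zn/NH4Cl (EtOH/H2O, rt) should reduce the azide to (2-amino-3,6-dibromophenyl)methanol F5. MnO2 (CH2Cl2, rt) should oxidise the benzylic alcohol selectively to 8, where the route is rejoined.

## Further compounds

F1 | step 5 | ethyl (E)-3-(2-azido-3,6-dibromophenyl)prop-2-enoate | CCOC(=O)/C=C/c1c(Br)ccc(Br)c1N=[N+]=[N-]
F2 | step 7 | 4,7-dibromo-1H-indole | Brc1ccc(Br)c2[nH]ccc12
F3 | step 7 | 3,4,7-tribromo-1H-indole | Brc1c[nH]c2c(Br)ccc(Br)c12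
F4 | step 3 | (2-azido-3,6-dibromophenyl)methanol | OCc1c(Br)ccc(Br)c1N=[N+]=[N-]
F5 | step 3 | (2-amino-3,6-dibromophenyl)methanol | Nc1c(Br)ccc(Br)c1CO
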